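**Assumption:** the SMILES is taken literally: the aroyl ring is 3,5-dihydroxy-4-prenylphenyl (no OH ortho to the ketone), and the cyclohexene is (1R,2S,6S) counted from the acyl-bearing carbon (acyl cis to the 2-aryl group, trans to the 6-aryl group).

## Retrosynthetic overview

1. Target 21 ⇐ triacetate 20 ⇐ benzylic alcohol 19: the aryl–C(O) bond is cut to give aryl iodide 18 and a masked aldehyde, lactol 13.
2. Lactol 13 ⇐ diene-chalcone 8 + enal 11: one amine-catalysed operation builds the cyclohexene (enantioselective endo [4+2]) and the pyran (hemiacetal from the neighbouring phenol), setting all three stereocentres.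
3. Diene-chalcone 8 ⇐ resacetophenone 1 by iodination, Claisen–Schmidt condensation and Suzuki coupling with dienylboronate 7; enal 11 ⇐ 4-acetoxybenzaldehyde by Wittig reaction.
4. Aryl iodide 18 ⇐ 1-iodo-3,5-dimethoxybenzene by demethylation, C2-prenylation and acetylation.
5. Ring order: all four arenes are bought; cyclohexene and pyran form together in step 6; the pyran is reopened in step 10.

## Route

**Step 1**
Reactants: 1 2,4-dihydroxyacetophenone
Product: 2 2,4-dihydroxy-3-iodoacetophenone
Conditions: I2 (0.4 equiv), HIO3 (0.2 equiv), EtOH/H2O, rt to 40 °C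
Reagents that add atoms: iodine, II; iodic acid, O[I](=O)=O
Why: Electrophilic aromatic iodination; the carbon between the two hydroxyls (ortho to both) is the most activated position of resacetophenone and is iodinated selectively.

**Step 2**
Reactants: 2 2,4-dihydroxy-3-iodoacetophenone; 3 4-hydroxybenzaldehyde
Product: 4 (E)-1-(2,4-dihydroxy-3-iodophenyl)-3-(4-hydroxyphenyl)prop-2-en-1-one
Conditions: BF3·OEt2 (2.5 equiv), 1,4-dioxane, rt
Reagents that add atoms: none
Why: BF3-mediated Claisen–Schmidt (crossed aldol) condensation works on unprotected hydroxyacetophenones and hydroxybenzaldehydes and gives the E-enone after dehydration.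

**Step 3**
Reactants: 5 2-methylbut-1-en-3-yne; 6 pinacolborane
Product: 7 (E)-4,4,5,5-tetramethyl-2-(3-methylbuta-1,3-dien-1-yl)-1,3,2-dioxaborolane
Conditions: Cp2Zr(H)Cl (5 mol %), Et3N (10 mol %), neat, 60 °C
Reagents that add atoms: none
Why: Zirconium-catalysed syn, anti-Markovnikov hydroboration of the terminal alkyne gives only the E-alkenylboronate and leaves the 1,1-disubstituted alkene alone.

**Step 4**
Reactants: 4 iodochalcone; 7 dienylboronate
Product: 8 (E)-1-[2,4-dihydroxy-3-[(1E)-3-methylbuta-1,3-dien-1-yl]phenyl]-3-(4-hydroxyphenyl)prop-2-en-1-one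
Conditions: Pd(OAc)2 (3 mol %), SPhos (6 mol %), K3PO4 (5 equiv), dioxane/H2O 4:1, 60 °C, degassed; pH 6 buffer work-up at 0 °C; use at once
Reagents that add atoms: none
Why: Suzuki–Miyaura coupling proceeds with retention of the E-alkene geometry, tolerates free phenols, and the polyphenoxide chalcone is too deactivated to close to the flavanone.

**Step 5**
Reactants: 9 4-acetoxybenzaldehyde; 10 (triphenylphosphoranylidene)acetaldehyde
Product: 11 (E)-4-acetoxycinnamaldehyde
Conditions: toluene, 80 °C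
Reagents that add atoms: none
Why: Wittig two-carbon homologation with the stabilised formyl ylide gives the E-enal, and the aryl acetate is inert to the ylide.

**Step 6**
Reactants: 8 diene-chalcone; 11 (E)-4-acetoxycinnamaldehyde (1.5 equiv)
Product: 13 4-[(6aR,7S,10aS)-1,6-dihydroxy-2-[(E)-3-(4-hydroxyphenyl)prop-2-enoyl]-9-methyl-6a,7,8,10a-tetrahydro-6H-benzo[c]chromen-7-yl]phenyl acetate (lactol; C6 anomers), via open hydroxy-aldehyde Diels–Alder adduct 12 (not isolated)
Conditions: (2S,5S)-5-benzyl-2-tert-butyl-3-methylimidazolidin-4-one·TFA (20 mol %), MeCN/H2O 19:1, −10 to 4 °C, 48–72 h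
Reagents that add atoms: none
Why: Proposed new method: the closest known reaction is the imidazolidinone (iminium) catalysed enantioselective Diels–Alder reaction of cinnamaldehydes, here extended to an acyclic 1-aryl-3-methylbutadiene carrying free phenols. The E-iminium ion of 11 is attacked at its β-carbon by the unsubstituted diene terminus (the 1-aryl and 3-methyl directing effects agree). The C5 benzyl group shields the Re face, so Si-face addition sets C7 (S) and C6a (R), and the endo transition state places the formyl cis to the 2,6-dihydroxyaryl group (C10a S). After hydrolysis the cis aldehyde 12 is captured by the non-chelated ortho phenol as a six-membered hemiacetal, so the cyclohexene and pyran rings form in one operation and the α-centre is protected from amine-mediated epimerisation. Any lactol formed through the other ortho phenol converges in step 10.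

**Step 7**
Reactants: 14 1-iodo-3,5-dimethoxybenzene
Product: 15 5-iodobenzene-1,3-diol
Conditions: BBr3 (2.5 equiv), CH2Cl2, −78 °C to rt; H2O
Reagents that add atoms: none
Why: Lewis-acid ether cleavage (BBr3 demethylation) of both aryl methyl ethers; the aryl iodide is unaffected.

**Step 8**
Reactants: 15 5-iodobenzene-1,3-diol; 16 3-methylbut-2-en-1-ol (prenol)
Product: 17 5-iodo-2-(3-methylbut-2-en-1-yl)benzene-1,3-diol
Conditions: acidic Al2O3, 1,2-dichloroethane, reflux
Reagents that add atoms: none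
Why: Alumina-templated Friedel–Crafts ortho-allylation; the surface-bound resorcinol delivers the prenyl cation to C2 (ortho to both OH and remote from iodine), as for 5-alkylresorcinols, and the mild solid acid limits chroman formation.

**Step 9**
Reactants: 17 5-iodo-2-prenylresorcinol
Product: 18 5-iodo-2-(3-methylbut-2-en-1-yl)-1,3-phenylene diacetate
Conditions: Ac2O, pyridine, DMAP (cat.), CH2Cl2, 0 °C to rt
Reagents that add atoms: acetic anhydride, CC(=O)OC(C)=O
Why: DMAP-catalysed O-acetylation masks the electron-rich prenylresorcinol against the later oxidant and stops prenyl/OH cyclisation.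

**Step 10**
Reactants: 13 lactol; 18 aryl iodide diacetate (2.5 equiv)
Product: 19 5-[hydroxy[(1R,2S,6S)-6-(4-acetoxyphenyl)-2-[2,6-dihydroxy-3-[(E)-3-(4-hydroxyphenyl)prop-2-enoyl]phenyl]-4-methylcyclohex-3-en-1-yl]methyl]-2-(3-methylbut-2-en-1-yl)-1,3-phenylene diacetate (carbinol epimers)
Conditions: CrCl2 (8 equiv), NiCl2 (2 mol %), DMF, rt; aqueous work-up
Reagents that add atoms: none
Why: Nozaki–Hiyama–Kishi reaction: the arylchromium(III) species formed via Ni adds only to the aldehyde in equilibrium with the phenolic lactol, ignores the enone and aryl acetates, tolerates free OH, and is non-basic so the ring stereocentres are untouched (the new carbinol centre is destroyed in step 11).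

**Step 11**
Reactants: 19 benzylic alcohol
Product: 20 5-[[(1R,2S,6S)-6-(4-acetoxyphenyl)-2-[2,6-dihydroxy-3-[(E)-3-(4-hydroxyphenyl)prop-2-enoyl]phenyl]-4-methylcyclohex-3-en-1-yl]carbonyl]-2-(3-methylbut-2-en-1-yl)-1,3-phenylene diacetate
Conditions: Dess–Martin periodinane (1.3 equiv), CH2Cl2, 0 °C to rt
Reagents that add atoms: none
Why: Dess–Martin oxidation of the secondary benzylic alcohol is non-basic, so the epimerisable centre next to the new ketone keeps its cis configuration; the remaining free phenols are acyl-deactivated.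

**Step 12**
Reactants: 20 triacetate
Product: 21 (E)-1-[3-[(1S,5S,6R)-6-[3,5-dihydroxy-4-(3-methylbut-2-en-1-yl)benzoyl]-5-(4-hydroxyphenyl)-3-methylcyclohex-2-en-1-yl]-2,4-dihydroxyphenyl]-3-(4-hydroxyphenyl)prop-2-en-1-one
Conditions: K2CO3 (0.3 equiv), MeOH/THF, 0 °C, 30 min; AcOH quench
Reagents that add atoms: none
Why: Base-catalysed transesterification (methanolysis) of the three aryl acetates is fast at 0 °C, well before enolisation of the hindered ketone or flavanone closure of the chalcone can occur.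

## Compound list

1 | 2,4-dihydroxyacetophenone | CC(=O)c1ccc(O)cc1O | starting material
2 | 2,4-dihydroxy-3-iodoacetophenone | CC(=O)c1ccc(O)c(I)c1O | intermediate
3 | 4-hydroxybenzaldehyde | O=Cc1ccc(O)cc1 | starting material
4 | (E)-1-(2,4-dihydroxy-3-iodophenyl)-3-(4-hydroxyphenyl)prop-2-en-1-one | O=C(/C=C/c1ccc(O)cc1)c1ccc(O)c(I)c1O | intermediate
5 | 2-methylbut-1-en-3-yne | C=C(C)C#C | starting material
6 | pinacolborane | CC1(C)OBOC1(C)C | starting material
7 | (E)-4,4,5,5-tetramethyl-2-(3-methylbuta-1,3-dien-1-yl)-1,3,2-dioxaborolane | C=C(C)/C=C/B1OC(C)(C)C(C)(C)O1 | intermediate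
8 | (E)-1-[2,4-dihydroxy-3-[(1E)-3-methylbuta-1,3-dien-1-yl]phenyl]-3-(4-hydroxyphenyl)prop-2-en-1-one | C=C(C)/C=C/c1c(O)ccc(C(=O)/C=C/c2ccc(O)cc2)c1O | intermediate
9 | 4-acetoxybenzaldehyde | CC(=O)Oc1ccc(C=O)cc1 | starting material
10 | (triphenylphosphoranylidene)acetaldehyde | O=CC=P(c1ccccc1)(c1ccccc1)c1ccccc1 | starting material
11 | (E)-4-acetoxycinnamaldehyde | CC(=O)Oc1ccc(/C=C/C=O)cc1 | intermediate
12 | (1R,2S,6S)-6-(4-acetoxyphenyl)-2-[2,6-dihydroxy-3-[(E)-3-(4-hydroxyphenyl)prop-2-enoyl]phenyl]-4-methylcyclohex-3-ene-1-carbaldehyde | O=C[C@H]1[C@@H](c2c(O)ccc(C(=O)/C=C/c3ccc(O)cc3)c2O)C=C(C)C[C@@H]1c1ccc(OC(C)=O)cc1 | intermediate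
13 | 4-[(6aR,7S,10aS)-1,6-dihydroxy-2-[(E)-3-(4-hydroxyphenyl)prop-2-enoyl]-9-methyl-6a,7,8,10a-tetrahydro-6H-benzo[c]chromen-7-yl]phenyl acetate (C6 anomers) | OC1[C@H]2[C@@H](c3c(O1)ccc(C(=O)/C=C/c4ccc(O)cc4)c3O)C=C(C)C[C@@H]2c2ccc(OC(C)=O)cc2 | intermediate
14 | 1-iodo-3,5-dimethoxybenzene | COc1cc(I)cc(OC)c1 | starting material
15 | 5-iodobenzene-1,3-diol | Oc1cc(O)cc(I)c1 | intermediate
16 | 3-methylbut-2-en-1-ol | CC(C)=CCO | starting material
17 | 5-iodo-2-(3-methylbut-2-en-1-yl)benzene-1,3-diol | CC(C)=CCc1c(O)cc(I)cc1O | intermediate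
18 | 5-iodo-2-(3-methylbut-2-en-1-yl)-1,3-phenylene diacetate | CC(C)=CCc1c(OC(C)=O)cc(I)cc1OC(C)=O | intermediate
19 | 5-[hydroxy[(1R,2S,6S)-6-(4-acetoxyphenyl)-2-[2,6-dihydroxy-3-[(E)-3-(4-hydroxyphenyl)prop-2-enoyl]phenyl]-4-methylcyclohex-3-en-1-yl]methyl]-2-(3-methylbut-2-en-1-yl)-1,3-phenylene diacetate (carbinol epimers) | CC(C)=CCc1c(OC(C)=O)cc(C(O)[C@H]2[C@@H](c3c(O)ccc(C(=O)/C=C/c4ccc(O)cc4)c3O)C=C(C)C[C@@H]2c2ccc(OC(C)=O)cc2)cc1OC(C)=O | intermediate
20 | 5-[[(1R,2S,6S)-6-(4-acetoxyphenyl)-2-[2,6-dihydroxy-3-[(E)-3-(4-hydroxyphenyl)prop-2-enoyl]phenyl]-4-methylcyclohex-3-en-1-yl]carbonyl]-2-(3-methylbut-2-en-1-yl)-1,3-phenylene diacetate | CC(C)=CCc1c(OC(C)=O)cc(C(=O)[C@H]2[C@@H](c3c(O)ccc(C(=O)/C=C/c4ccc(O)cc4)c3O)C=C(C)C[C@@H]2c2ccc(OC(C)=O)cc2)cc1OC(C)=O | intermediate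
21 | (E)-1-[3-[(1S,5S,6R)-6-[3,5-dihydroxy-4-(3-methylbut-2-en-1-yl)benzoyl]-5-(4-hydroxyphenyl)-3-methylcyclohex-2-en-1-yl]-2,4-dihydroxyphenyl]-3-(4-hydroxyphenyl)prop-2-en-1-one | CC(C)=CCc1c(O)cc(C(=O)[C@H]2[C@@H](c3c(O)ccc(C(=O)/C=C/c4ccc(O)cc4)c3O)C=C(C)C[C@@H]2c2ccc(O)cc2)cc1O | target

## Step count and risks

Total steps: 12. Longest linear sequence: 7 (steps 1, 2, 4, 6, 10, 11, 12).

**Step 6 (most likely to fail).** The free-phenol diene may isomerise to a 2,2-dimethylchromene under the acidic co-catalyst, the iminium ion may react too slowly, or endo control may be poor. The fallback sets out from 8 and comes back at 20, closing the same two rings under basic conditions. Compound 8 is treated with (E)-4-acetoxycinnamoyl chloride F1 (from commercial 4-acetoxycinnamic acid and oxalyl chloride), 2,6-lutidine and the isothiourea (S)-benzotetramisole in CH2Cl2. The chiral α,β-unsaturated acylammonium ion (s-cis, S···O locked, phenyl shielding the Re face at the β-carbon) undergoes the Diels–Alder reaction, and the neighbouring phenoxide releases the catalyst by lactonisation; reversible acyl transfer returns any O-acylated phenol to the productive path. This gives the cis-fused lactone 4-[(6aR,7S,10aS)-1-hydroxy-2-[(E)-3-(4-hydroxyphenyl)prop-2-enoyl]-9-methyl-6-oxo-6a,7,8,10a-tetrahydro-6H-benzo[c]chromen-7-yl]phenyl acetate F2. Anhydrous Pd–NHC acyl C–O Suzuki coupling of this activated p-acylaryl ester with 2-(3-methylbut-2-en-1-yl)-5-(4,4,5,5-tetramethyl-1,3,2-dioxaborolan-2-yl)-1,3-phenylene diacetate F3 (from 18, B2pin2, Pd(dppf)Cl2, KOAc) opens the lactone directly to ketone 20.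

**Step 10.** The hindered aldehyde is masked as a lactol and three acidic phenols are present, so the Ni/Cr coupling may stall or give biaryl. The fallback sets out from 13 and 18 and comes back at 19, replacing the in situ redox coupling by a preformed, ester-tolerant organometallic. Zinc insertion into 18 (Zn dust, LiCl, THF) gives [3,5-diacetoxy-4-(3-methylbut-2-en-1-yl)phenyl]zinc iodide F4. Transmetalation with ClTi(OiPr)3 gives [3,5-diacetoxy-4-(3-methylbut-2-en-1-yl)phenyl]titanium triisopropoxide F5. The lactol and phenol OH groups of 13 exchange onto titanium and the aryl group is delivered only to the aldehyde carbon at −20 to 0 °C, giving 19.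

**Step 8.** Prenylation may occur at C4 instead of C2, or the product may cyclise to a chroman. The fallback sets out from 15 and comes back at 17, fixing the regiochemistry by directed metalation. Compound 15 is converted (MOMCl, iPr2NEt) into 1-iodo-3,5-bis(methoxymethoxy)benzene F6. LiTMP at −78 °C removes the proton flanked by both MOM ethers to give [4-iodo-2,6-bis(methoxymethoxy)phenyl]lithium F7 (not isolated). Prenyl bromide then gives 5-iodo-1,3-bis(methoxymethoxy)-2-(3-methylbut-2-en-1-yl)benzene F8 by direct SN2 alkylation. Dilute HCl in MeOH at rt removes both MOM groups to give 17.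

## Further compounds

F1 | step 6 | (E)-4-acetoxycinnamoyl chloride | CC(=O)Oc1ccc(/C=C/C(=O)Cl)cc1
F2 | step 6 | 4-[(6aR,7S,10aS)-1-hydroxy-2-[(E)-3-(4-hydroxyphenyl)prop-2-enoyl]-9-methyl-6-oxo-6a,7,8,10a-tetrahydro-6H-benzo[c]chromen-7-yl]phenyl acetate | O=C1[C@H]2[C@@H](c3c(O1)ccc(C(=O)/C=C/c4ccc(O)cc4)c3O)C=C(C)C[C@@H]2c2ccc(OC(C)=O)cc2
F3 | step 6 | 2-(3-methylbut-2-en-1-yl)-5-(4,4,5,5-tetramethyl-1,3,2-dioxaborolan-2-yl)-1,3-phenylene diacetate | CC(C)=CCc1c(OC(C)=O)cc(B2OC(C)(C)C(C)(C)O2)cc1OC(C)=O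
F4 | step 10 | [3,5-diacetoxy-4-(3-methylbut-2-en-1-yl)phenyl]zinc iodide | CC(C)=CCc1c(OC(C)=O)cc([Zn]I)cc1OC(C)=O
F5 | step 10 | [3,5-diacetoxy-4-(3-methylbut-2-en-1-yl)phenyl]titanium triisopropoxide | CC(C)=CCc1c(OC(C)=O)cc([Ti](OC(C)C)(OC(C)C)OC(C)C)cc1OC(C)=O
F6 | step 8 | 1-iodo-3,5-bis(methoxymethoxy)benzene | COCOc1cc(I)cc(OCOC)c1
F7 | step 8 | [4-iodo-2,6-bis(methoxymethoxy)phenyl]lithium | COCOc1cc(I)cc(OCOC)c1[Li]
F8 | step 8 | 5-iodo-1,3-bis(methoxymethoxy)-2-(3-methylbut-2-en-1-yl)benzene | CC(C)=CCc1c(OCOC)cc(I)cc1OCOC
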